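Over days the grey run, which is this very flask followed so far, stops changing, so we ask what it holds at 15 d. Partner turns into second intermediate, and that captures open intermediate to give target, while open intermediate also turns into side product.

- grey: starting material 0.10 M (in portions, 3); partner 0.12 M; the very flask that is asked about, followed so far; portions every 1.0 h
- flask: starting material 0.10 M (in portions, 3); partner 0.120 M; time 15 d; the portions of starting material follow each other after 1.0 h, the first at the start

- grey (time / d: starting material / %, target / %, side product / %): 1.04: 9.6, 75.6, 14.7; 2.08: 0.4, 83.8, 16.0; 3.00: 0.7, 83.5, 15.2; 4.00: 0, 84.7, 16.2; 5.00: 0, 84.0, 16.4; 6.00: 0.7, 84.3, 15.7

(standard deviation of a reading: 0.5 percentage points)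

- target is meant together with its crystals
- solid, in amounts per volume of the solution: crystals
- reactions considered so far: open intermediate -> side product; open intermediate + second intermediate -> target; starting material <-> open intermediate; partner -> second intermediate; crystals <-> target
- the reaction counts as stopped when no species that holds the starting material changes by six tenths of a point or more over the second half of the time
- a reading of starting material is of its free form alone

* the state of affairs at 15 d: stopped, and by what, or still going (forward and back rates have come level / it is still moving / all of the starting material has reacted)
* how much of the starting material has reacted by 15 d
* how much target there is at 15 d, in percent of the starting material charged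
* how much side product there is at 15 d, in percent of the starting material charged

Is anything still moving? From 2.08 d to 6.00 d target in the grey run changes by 0.5 percentage points, the size of the scatter of one reading (0.5 points), and starting material reads 0.360 % on average. So we read the end of this flask from the means of those readings: target 84.1 %, side product 15.9 %.

How did open intermediate split? The quotient of these means, 5.29, is what we call the capture ratio: target made per side product made, which is the mean over the run of the rate of capture over the rate of loss, weighted by the rate of loss.

What does that mean rest on? The rate of capture goes with c(second intermediate). Starting material, 0.10 M against 0.12 M of partner, is the limiting reagent. Target took 0.0841 M, which leaves 0.0359 M as partner and second intermediate together. If c(second intermediate) climbs roughly straight from zero to that, its mean is 0.0180 M, half of it, and we try the capture ratio as proportional to it.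

The forecast says all of the starting material has reacted, with 100 % reacted, target 84.1 % and side product 15.9 %, on the ground that “Nothing drifts, and the mass balance closes”.

The flask gives all of the starting material has reacted, with 100 % reacted, target 84.2 % (crystals 33.2 % counted within it) and side product 15.8 %.

    open intermediate → side product (k = 0.190 /h)
    open intermediate + second intermediate → target (k = 44.0 /M/h)
    starting material ⇌ open intermediate (K = 1.40, k = 0.110 /h)
    partner → second intermediate (k = 0.0890 /h)
    crystals ⇌ target, rate k5*(cs5 - [target]) while solid is left; crystals form when [target] > cs5 (solubility = 0.0510 M, k = 2.70 /h)

At 0.325 d this flask's open intermediate went on to target 5.3 times as fast as to side product, beside the capture ratio 5.29 from the readings, and the falling out of crystals shifts side product by nothing. The neighbour flask with 0.025 M of starting material ends with 0.0973 M of second intermediate against 0.0358 M in this flask, so the capture ratio scaled by that becomes 14.4, which means side product 6.50 %; that neighbour flask holds 9.27 %, a capture ratio of 9.79.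

The readings were computed with made-up constants; scatter was added.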